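**Retrosynthetic overview**

1. The strategy rests on ring C of the (2S)-flavanone (O1, C2, C3, C4, C4a, C8a). The O1–C2 and C3–C4 bonds are cut together, giving styrene (C2, C3 and ring B) and a 4-methoxy ortho-quinone methide (oxa-diene O1–C8a–C4a–C4) generated from salicylaldehyde 6. C2, the only stereocentre, is set in this step.
2. The adduct carries C4 as a methyl ether. The C8 ester chain is first taken to the tertiary carbinol with MeMgBr, then DDQ oxidises the C4 ether to the ketone, and the 5-O-benzyl group is removed last.
3. Salicylaldehyde 6 comes from phenol ester 5 by phenoxide-directed ortho-formylation. 5 comes from aldehyde 3 by Wittig extension and conjugate reduction, so the formyl carbon of 3 becomes the benzylic CH2 on C8.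
4. 3 comes from 5-methoxyresorcinol by Vilsmeier formylation and O-benzylation para to the formyl group. Chelation, not statistics, therefore fixes the 5-OBn / 7-OMe / free O1-H pattern.
5. Ring order: ring A is bought, ring B arrives with styrene, and ring C is the only ring formed (step 6).

Key step: step 6

Remark on the chemistry: C4 of compounds 11 and 12 is a mixture of epimers and is drawn without configuration, because it becomes the carbonyl carbon in step 8. The enantiomer of the acid catalyst that delivers 2S has to be found by experiment.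

**Route**

Step 1
Reactants: 1 5-methoxyresorcinol (5-methoxybenzene-1,3-diol)
Product: 2 2,4-dihydroxy-6-methoxybenzaldehyde
Conditions: POCl3, DMF, MeCN, 0 °C to rt; then H2O, 50 °C
Reagents that add atoms: N,N-dimethylformamide, CN(C)C=O; water, O
Why: Vilsmeier–Haack formylation, in which the chloroiminium electrophile should attack the carbon para to one hydroxyl and between OH and OMe (two equivalent sites) in preference to the carbon between the two hydroxyls, the minor 2,6-dihydroxy-4-methoxy isomer being removed by crystallisation.

Step 2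
Reactants: 2 2,4-dihydroxy-6-methoxybenzaldehyde
Product: 3 4-(benzyloxy)-2-hydroxy-6-methoxybenzaldehyde
Conditions: BnBr (1.05 equiv), K2CO3 (1.1 equiv), acetone, rt to 40 °C
Reagents that add atoms: benzyl bromide, BrCc1ccccc1
Why: Williamson etherification selective for the 4-OH, which is para to the formyl group, more acidic and not hydrogen-bonded, while the 2-OH is held in a chelate with the carbonyl.

Step 3
Reactants: 3 4-(benzyloxy)-2-hydroxy-6-methoxybenzaldehyde
Product: 4 methyl (2E)-3-[4-(benzyloxy)-2-hydroxy-6-methoxyphenyl]prop-2-enoate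
Conditions: Ph3P=CHCO2Me (1.3 equiv), toluene, 80 °C
Reagents that add atoms: methyl (triphenylphosphoranylidene)acetate, COC(=O)C=P(c1ccccc1)(c1ccccc1)c1ccccc1
Why: Wittig olefination with a stabilised ylide, which tolerates the free phenol and should give the E-enoate, whose geometry keeps the phenol from closing to the coumarin.

Step 4
Reactants: 4 methyl (2E)-3-[4-(benzyloxy)-2-hydroxy-6-methoxyphenyl]prop-2-enoate
Product: 5 methyl 3-[4-(benzyloxy)-2-hydroxy-6-methoxyphenyl]propanoate
Conditions: NiCl2·6H2O (0.2 equiv), NaBH4 (3 equiv), MeOH/THF, 0 °C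
Reagents that add atoms: none
Why: Conjugate reduction of the cinnamate C=C by Ni2B formed in situ, which leaves the aryl benzyl ether and the methyl ester untouched, with methanol as solvent keeping the product as the open methyl ester.

Step 5
Reactants: 5 methyl 3-[4-(benzyloxy)-2-hydroxy-6-methoxyphenyl]propanoate
Product: 6 methyl 3-[4-(benzyloxy)-3-formyl-2-hydroxy-6-methoxyphenyl]propanoate
Conditions: MgCl2 (anhydrous, 2 equiv), Et3N (4 equiv), (CH2O)n (6 equiv), MeCN, 70 °C; 1 M HCl work-up
Reagents that add atoms: paraformaldehyde (as formaldehyde), C=O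
Why: Casnati–Skattebøl ortho-formylation, in which the chloromagnesium phenoxide (ArOMgCl) delivers formaldehyde only to the single free carbon ortho to the phenol oxygen (between OH and OBn, not the carbon between OBn and OMe) and excess formaldehyde serves as hydride acceptor to reach the aldehyde.

Step 6
Reactants: 6 methyl 3-[4-(benzyloxy)-3-formyl-2-hydroxy-6-methoxyphenyl]propanoate; 7 styrene; 8 trimethyl orthoformate
Product: 11 methyl 3-[(2S)-5-(benzyloxy)-4,7-dimethoxy-2-phenyl-3,4-dihydro-2H-chromen-8-yl]propanoate (mixture of C4 epimers), via dimethyl acetal 9 (not isolated), via 4-methoxy ortho-quinone methide 10 (not isolated)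
Conditions: 8 (2 equiv), confined chiral imidodiphosphorimidate (IDPi) Brønsted acid (5 mol%), CH2Cl2, rt; then 7 (5 equiv), −40 to −20 °C; Et3N quench
Reagents that add atoms: none
Why: Proposed new method: acid-catalysed exchange with 8 turns the aldehyde into dimethyl acetal 9, which the strong chiral acid ionises with loss of methanol to the O-protonated form of quinone methide 10, an aryl oxocarbenium ion stabilised by the three ring-A oxygens and paired with the confined chiral anion. The CH2 terminus of styrene attacks the methide carbon (C3–C4 bond, Prins-type) and the phenolic oxygen then collapses onto the benzylic cation developing next to the phenyl group (O1–C2 bond), so ring C closes as an asynchronous inverse-electron-demand oxa-[4+2] cycloaddition across O1–C8a–C4a–C4, the six-membered ring being completed by C–O bond formation. The closest known reactions are the achiral acid-catalysed three-component coupling of salicylaldehydes, orthoformates and styrenes to 4-alkoxyflavans and chiral Brønsted acid-catalysed [4+2] additions of styrenes to ortho-quinone methides; what is new is enantiocontrol with a 4-alkoxy quinone methide and an unfunctionalised styrene. C2 is fixed when the oxygen closes onto one enantioface of the styrene-derived carbon inside the chiral pocket, so the anion has to orient the styrene and not merely shield one face of the cation; C4 forms as a mixture of epimers and is oxidised later. Regioselectivity (phenyl at C2) follows from styrene polarisation, and chemoselectivity rests on the substrate: the methyl ester is inert to the acid where a tertiary alcohol would not be, the one free arene position (C6) should be outcompeted by excess styrene at low temperature, and the Et3N quench prevents re-ionisation of the C4 ether.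

Step 7
Reactants: 11 methyl 3-[(2S)-5-(benzyloxy)-4,7-dimethoxy-2-phenyl-3,4-dihydro-2H-chromen-8-yl]propanoate
Product: 12 4-[(2S)-5-(benzyloxy)-4,7-dimethoxy-2-phenyl-3,4-dihydro-2H-chromen-8-yl]-2-methylbutan-2-ol (mixture of C4 epimers)
Conditions: MeMgBr (4 equiv), THF, 0 °C to rt; sat. aq. NH4Cl
Reagents that add atoms: methylmagnesium bromide, C[Mg]Br
Why: Double Grignard addition to the methyl ester should give the tertiary carbinol, the C4 benzylic methyl ether and the benzyl ether being inert to MeMgBr in THF at 0 °C and C2 being untouched.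

Step 8
Reactants: 12 4-[(2S)-5-(benzyloxy)-4,7-dimethoxy-2-phenyl-3,4-dihydro-2H-chromen-8-yl]-2-methylbutan-2-ol
Product: 13 (2S)-5-(benzyloxy)-8-(3-hydroxy-3-methylbutyl)-7-methoxy-2-phenyl-2,3-dihydro-4H-chromen-4-one
Conditions: DDQ (1.2 equiv), CH2Cl2/pH 7 phosphate buffer (10:1), 0 °C
Reagents that add atoms: water, O
Why: DDQ abstracts hydride from the C4–H bond, which is benzylic to the 2,4,6-trioxygenated ring A and alpha to OMe (the reactivity used in oxidative cleavage of p-methoxybenzyl ethers), and water hydrolyses the resulting oxocarbenium ion to the ketone under buffered conditions that spare the tertiary alcohol, the benzyl ether and the C2 stereocentre.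

Step 9
Reactants: 13 (2S)-5-(benzyloxy)-8-(3-hydroxy-3-methylbutyl)-7-methoxy-2-phenyl-2,3-dihydro-4H-chromen-4-one
Product: 14 (2S)-5-hydroxy-8-(3-hydroxy-3-methylbutyl)-7-methoxy-2-phenyl-2,3-dihydro-4H-chromen-4-one (CNP0160063.1)
Conditions: H2 (1 atm), 10% Pd/C, EtOAc, rt
Reagents that add atoms: none
Why: Hydrogenolysis of the aryl benzyl ether over Pd/C under neutral conditions, which should leave the tertiary alcohol and the aryl ketone intact and cannot epimerise C2 by base-induced ring opening.

**Compound list**

1 | 5-methoxyresorcinol | COc1cc(O)cc(O)c1 | starting material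
2 | 2,4-dihydroxy-6-methoxybenzaldehyde | COc1cc(O)cc(O)c1C=O | intermediate
3 | 4-(benzyloxy)-2-hydroxy-6-methoxybenzaldehyde | COc1cc(OCc2ccccc2)cc(O)c1C=O | intermediate
4 | methyl (2E)-3-[4-(benzyloxy)-2-hydroxy-6-methoxyphenyl]prop-2-enoate | COC(=O)/C=C/c1c(O)cc(OCc2ccccc2)cc1OC | intermediate
5 | methyl 3-[4-(benzyloxy)-2-hydroxy-6-methoxyphenyl]propanoate | COC(=O)CCc1c(O)cc(OCc2ccccc2)cc1OC | intermediate
6 | methyl 3-[4-(benzyloxy)-3-formyl-2-hydroxy-6-methoxyphenyl]propanoate | COC(=O)CCc1c(OC)cc(OCc2ccccc2)c(C=O)c1O | intermediate
7 | styrene | C=Cc1ccccc1 | starting material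
8 | trimethyl orthoformate | COC(OC)OC | starting material
9 | methyl 3-[4-(benzyloxy)-3-(dimethoxymethyl)-2-hydroxy-6-methoxyphenyl]propanoate (dimethyl acetal) | COC(=O)CCc1c(OC)cc(OCc2ccccc2)c(C(OC)OC)c1O | intermediate
10 | methyl 3-[4-(benzyloxy)-2-methoxy-5-(methoxymethylidene)-6-oxocyclohexa-1,3-dien-1-yl]propanoate (4-methoxy ortho-quinone methide, present as its O-protonated ion pair; alkene geometry not defined) | COC(=O)CCC1=C(OC)C=C(OCc2ccccc2)C(=COC)C1=O | intermediate
11 | methyl 3-[(2S)-5-(benzyloxy)-4,7-dimethoxy-2-phenyl-3,4-dihydro-2H-chromen-8-yl]propanoate (C4 epimers) | COC(=O)CCc1c(OC)cc(OCc2ccccc2)c2c1O[C@H](c1ccccc1)CC2OC | intermediate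
12 | 4-[(2S)-5-(benzyloxy)-4,7-dimethoxy-2-phenyl-3,4-dihydro-2H-chromen-8-yl]-2-methylbutan-2-ol (C4 epimers) | CC(C)(O)CCc1c(OC)cc(OCc2ccccc2)c2c1O[C@H](c1ccccc1)CC2OC | intermediate
13 | (2S)-5-(benzyloxy)-8-(3-hydroxy-3-methylbutyl)-7-methoxy-2-phenyl-2,3-dihydro-4H-chromen-4-one | COc1cc(OCc2ccccc2)c2c(c1CCC(C)(C)O)O[C@H](c1ccccc1)CC2=O | intermediate
14 | (2S)-5-hydroxy-8-(3-hydroxy-3-methylbutyl)-7-methoxy-2-phenyl-2,3-dihydro-4H-chromen-4-one | COc1cc(O)c2c(c1CCC(C)(C)O)O[C@H](c1ccccc1)CC2=O | target

**Step count**

Total steps: 9. Longest linear sequence: 9 (from 5-methoxyresorcinol).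

**Steps most likely to fail**

Step 6. The chiral anion may orient the styrene too weakly, so that C2 forms with poor enantioselectivity. The strongly stabilised cation may also add styrene so slowly that styrene oligomerisation, Friedel–Crafts self-condensation at C6 or re-ionisation of the C4 ether take over. The fallback uses known chemistry and sets out from 6. The same three-component coupling with an achiral acid (p-TsOH or Sc(OTf)3, 7 and 8, CH2Cl2) should give racemic methyl 3-[5-(benzyloxy)-4,7-dimethoxy-2-phenyl-3,4-dihydro-2H-chromen-8-yl]propanoate F1. MeMgBr in THF should convert it into racemic 4-[5-(benzyloxy)-4,7-dimethoxy-2-phenyl-3,4-dihydro-2H-chromen-8-yl]-2-methylbutan-2-ol F2, and DDQ in wet CH2Cl2 into racemic 5-(benzyloxy)-8-(3-hydroxy-3-methylbutyl)-7-methoxy-2-phenyl-2,3-dihydro-4H-chromen-4-one F3. Kinetic resolution by asymmetric transfer hydrogenation (RuCl(p-cymene)(TsDPEN), HCO2H/Et3N), with the catalyst enantiomer chosen so that the (2R)-ketone reacts faster, should remove that enantiomer as (2R,4R)-5-(benzyloxy)-8-(3-hydroxy-3-methylbutyl)-7-methoxy-2-phenyl-3,4-dihydro-2H-chromen-4-ol F4. The unreacted (2S)-ketone is 13, where the route is rejoined; at most half of the material is recovered.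

Step 5. The chloromagnesium phenoxide may lactonise onto the neighbouring methyl ester, giving a dihydrocoumarin that has no phenoxide left to direct formylation. Reaction at the carbon flanked by OH and OBn may also be slow. The fallback sets out from 4. The same MgCl2/Et3N/(CH2O)n formylation is run on the E-enoate, whose geometry makes lactonisation impossible, to give methyl (2E)-3-[4-(benzyloxy)-3-formyl-2-hydroxy-6-methoxyphenyl]prop-2-enoate F5. Homogeneous hydrogenation with RhCl(PPh3)3 and H2 in benzene/EtOH should then saturate the C=C while leaving the chelated aldehyde and the benzyl ether, which returns to the route at 6.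

Step 8. The oxocarbenium ion may lose a C3 proton instead of being trapped by water, and the resulting enol ether may be dehydrogenated further towards the flavone, destroying the C2 stereocentre. Competing hydride abstraction at C2 is a second possibility. The fallback sets out from 12. Mild aqueous solvolysis of the doubly activated benzylic methyl ether (PPTS, acetone/H2O, rt) should give (2S)-5-(benzyloxy)-8-(3-hydroxy-3-methylbutyl)-7-methoxy-2-phenyl-3,4-dihydro-2H-chromen-4-ol F6 as C4 epimers. Dess–Martin periodinane buffered with NaHCO3 in CH2Cl2 then oxidises the secondary benzylic alcohol, but not the tertiary one, to return to the route at 13.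

**Further compounds**

F1 | step 6 | racemic methyl 3-[5-(benzyloxy)-4,7-dimethoxy-2-phenyl-3,4-dihydro-2H-chromen-8-yl]propanoate | COC(=O)CCc1c(OC)cc(OCc2ccccc2)c2c1OC(c1ccccc1)CC2OC
F2 | step 6 | racemic 4-[5-(benzyloxy)-4,7-dimethoxy-2-phenyl-3,4-dihydro-2H-chromen-8-yl]-2-methylbutan-2-ol | CC(C)(O)CCc1c(OC)cc(OCc2ccccc2)c2c1OC(c1ccccc1)CC2OC
F3 | step 6 | racemic 5-(benzyloxy)-8-(3-hydroxy-3-methylbutyl)-7-methoxy-2-phenyl-2,3-dihydro-4H-chromen-4-one | COc1cc(OCc2ccccc2)c2c(c1CCC(C)(C)O)OC(c1ccccc1)CC2=O
F4 | step 6 | (2R,4R)-5-(benzyloxy)-8-(3-hydroxy-3-methylbutyl)-7-methoxy-2-phenyl-3,4-dihydro-2H-chromen-4-ol | COc1cc(OCc2ccccc2)c2c(c1CCC(C)(C)O)O[C@@H](c1ccccc1)C[C@H]2O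
F5 | step 5 | methyl (2E)-3-[4-(benzyloxy)-3-formyl-2-hydroxy-6-methoxyphenyl]prop-2-enoate | COC(=O)/C=C/c1c(OC)cc(OCc2ccccc2)c(C=O)c1O
F6 | step 8 | (2S)-5-(benzyloxy)-8-(3-hydroxy-3-methylbutyl)-7-methoxy-2-phenyl-3,4-dihydro-2H-chromen-4-ol (C4 epimers) | COc1cc(OCc2ccccc2)c2c(c1CCC(C)(C)O)O[C@H](c1ccccc1)CC2O
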